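## Retrosynthetic overview
- Target (13) ⇒ late photoredox anti-Markovnikov bromochlorination of the cyclohexene ring of 10, which is then the only alkene left (new method).
- 10 ⇒ ketone 9 (reduction sets C8–OH) ⇒ electrochemical 6-endo bromoetherification of ketol 7, which closes the tetrahydropyran ring and sets C10.
- 7 ⇒ Pummerer reaction of α-prenylated β-hydroxy sulfoxide 6 ⇒ 4 ⇒ photochemical thiol–olefin co-oxidation of the isopropenyl group of (R)-limonene (1).
- Ring order: the cyclohexene ring and C1' come from 1, the tetrahydropyran forms in Step 4, and the cyclohexane halogens go on last in Step 6.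

Assumptions:
- (R)-(+)-Limonene gives the (1R) ring carbon of the target.
- C7 is set with only modest bias from C1' in Step 1, so the C7 epimers are separated chromatographically at 7.
- The minor ring-halide diastereomer from Step 6 is also separated chromatographically.

## Route

**Step 1**
Reactants: 1 (R)-(+)-limonene; 2 thiophenol; 3 dioxygen
Product: 4 (2S)-2-[(1R)-4-methylcyclohex-3-en-1-yl]-1-(phenylsulfinyl)propan-2-ol (C7 epimers and sulfoxide epimers carried as a mixture)
Conditions: PhSH (1.1 equiv, syringe pump), O2 (1 atm), PhSSPh (5 mol%), 365 nm LEDs, EtOAc, 0 °C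
Reagents that add atoms: thiophenol (Sc1ccccc1); O2 (O=O)
Why: Thiol–olefin co-oxidation (radical chain). PhS• adds to the less hindered, more reactive CH2 terminus of the 1,1-disubstituted isopropenyl group. The tertiary C7 radical traps O2, and the resulting hydroperoxide oxidizes the sulfide to the sulfoxide, leaving the tertiary alcohol. The trisubstituted ring alkene is untouched. C7 is set with modest facial bias from C1'.

**Step 2**
Reactants: 4; 5 prenyl bromide (1-bromo-3-methylbut-2-ene)
Product: 6 (2S)-6-methyl-2-[(1R)-4-methylcyclohex-3-en-1-yl]-3-(phenylsulfinyl)hept-5-en-2-ol (C8 and S epimers unspecified)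
Conditions: LDA (2.3 equiv), THF, −78 °C, 30 min; then 5 (1.2 equiv), −78 → 0 °C
Reagents that add atoms: prenyl bromide (CC(C)=CCBr)
Why: α-Sulfinyl carbanion alkylation of the O,C-dianion. SN2 at the primary prenyl carbon gives the linear C8–C9 bond. The new C8 and S stereocenters are destroyed in Step 3.

**Step 3**
Reactants: 6
Product: 7 (2S)-2-hydroxy-6-methyl-2-[(1R)-4-methylcyclohex-3-en-1-yl]hept-5-en-3-one
Conditions: TFAA (3 equiv), 2,6-lutidine (6 equiv), MeCN, 0 °C; then NaHCO3, MeOH/H2O, rt; chromatographic separation of the C7 epimers to give pure (7S)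
Reagents that add atoms: none (net R2CH–S(O)Ph → R2C=O + PhSH)
Why: Pummerer rearrangement. Thionium trapping by trifluoroacetate and mild hydrolysis give the C8 ketone. C7 is quaternary and cannot epimerize, and the mild base avoids an α-ketol shift.

**Step 4**
Reactants: 7; 8 tetrabutylammonium bromide
Product: 9 (2S,5S)-5-bromo-2,6,6-trimethyl-2-[(1R)-4-methylcyclohex-3-en-1-yl]oxan-3-one
Conditions: Bu4NBr (1.5 equiv), 2,6-lutidine (2 equiv), MeCN/CH2Cl2 1:1, undivided cell, graphite anode/Pt cathode, 5 mA (2.2 F/mol), 0 °C
Reagents that add atoms: tetrabutylammonium bromide ([Br-].CCCC[N+](CCCC)(CCCC)CCCC), supplying Br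
Why: Electrochemical bromoetherification. Anodic Br− oxidation gives Br+ equivalents. The bromonium on the prenyl alkene is opened anti by the tertiary OH at C11 (Markovnikov, 6-endo); the ketone is non-nucleophilic, so only O7 cyclizes. The chair-like transition state puts the large cyclohexenyl group and the new C10–Br bond equatorial, which sets C10 relative to C7 (cyclohexenyl and Br both equatorial, C7-Me axial). The C7–O bond is retained. Bromination of the ring alkene is reversible and has no irreversible outlet.

**Step 5**
Reactants: 9
Product: 10 (2S,3S,5S)-5-bromo-2,6,6-trimethyl-2-[(1R)-4-methylcyclohex-3-en-1-yl]oxan-3-ol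
Conditions: L-Selectride (1.5 equiv), THF, −78 °C, 2 h; then NaBO3·4H2O, 0 °C
Reagents that add atoms: none (hydride and proton, H only)
Why: Diastereoselective ketone reduction. The bulky hydride attacks the face of the smaller C7 methyl, anti to the cyclohexenyl group, so C8–OH ends up cis to the cyclohexenyl group, as in the target.

**Step 6**
Reactants: 10; 11 tetrabutylammonium chloride; 12 bromotrichloromethane
Product: 13 target, (2S,3S,5S)-5-bromo-2-[(1R,3S,4S)-4-bromo-3-chloro-4-methylcyclohexyl]-2,6,6-trimethyloxan-3-ol
Conditions: Bu4NCl (1.5 equiv), BrCCl3 (3 equiv), [Mes-Acr-Me]+ClO4− (5 mol%), HFIP (3 equiv), MeCN (0.05 M), 450 nm LEDs, 25 °C, N2, 16 h; chromatographic removal of the minor ring diastereomer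
Reagents that add atoms: tetrabutylammonium chloride ([Cl-].CCCC[N+](CCCC)(CCCC)CCCC), supplying Cl; bromotrichloromethane (BrC(Cl)(Cl)Cl), supplying Br
Why: Proposed new method: photoredox anti-Markovnikov vicinal chlorobromination. Excited acridinium oxidizes the trisubstituted alkene to its radical cation (or generates Cl• from Cl−). Chloride adds to the less substituted carbon C2, giving the tertiary C1 radical. Br-atom transfer from BrCCl3 then gives the tertiary bromide, and the reduced catalyst turns •CCl3 into CHCl3. This gives tertiary Br and secondary Cl, the reverse of polar BrCl addition. The closest known reactions are Nicewicz-type alkene radical-cation anti-Markovnikov additions and Kharasch-type halogen-atom transfer. In the half-chair with C1' equatorial, axial Cl at C2 and axial Br at C1 (trans-diaxial) give the target configuration, with facial bias from C1' (expected ~2–3:1; minor isomer separated).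

## Compound list
1 | (R)-(+)-limonene | CC1=CC[C@@H](CC1)C(C)=C | starting material
2 | thiophenol | Sc1ccccc1 | starting material
3 | dioxygen | O=O | starting material
4 | (2S)-2-[(1R)-4-methylcyclohex-3-en-1-yl]-1-(phenylsulfinyl)propan-2-ol | O[C@@](C)([C@@H]1CCC(C)=CC1)CS(=O)c1ccccc1 | intermediate
5 | prenyl bromide | CC(C)=CCBr | starting material
6 | (2S)-6-methyl-2-[(1R)-4-methylcyclohex-3-en-1-yl]-3-(phenylsulfinyl)hept-5-en-2-ol | O[C@@](C)([C@@H]1CCC(C)=CC1)C(CC=C(C)C)S(=O)c1ccccc1 | intermediate
7 | (2S)-2-hydroxy-6-methyl-2-[(1R)-4-methylcyclohex-3-en-1-yl]hept-5-en-3-one | O[C@@](C)([C@@H]1CCC(C)=CC1)C(=O)CC=C(C)C | intermediate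
8 | tetrabutylammonium bromide | CCCC[N+](CCCC)(CCCC)CCCC.[Br-] | starting material
9 | (2S,5S)-5-bromo-2,6,6-trimethyl-2-[(1R)-4-methylcyclohex-3-en-1-yl]oxan-3-one | CC1(C)O[C@@](C)([C@@H]2CCC(C)=CC2)C(=O)C[C@@H]1Br | intermediate
10 | (2S,3S,5S)-5-bromo-2,6,6-trimethyl-2-[(1R)-4-methylcyclohex-3-en-1-yl]oxan-3-ol | CC1(C)O[C@@](C)([C@@H]2CCC(C)=CC2)[C@@H](O)C[C@@H]1Br | intermediate
11 | tetrabutylammonium chloride | CCCC[N+](CCCC)(CCCC)CCCC.[Cl-] | starting material
12 | bromotrichloromethane | BrC(Cl)(Cl)Cl | starting material
13 | target (2S,3S,5S)-5-bromo-2-[(1R,3S,4S)-4-bromo-3-chloro-4-methylcyclohexyl]-2,6,6-trimethyloxan-3-ol | CC1(C)O[C@@](C)([C@@H]2CC[C@](C)(Br)[C@@H](Cl)C2)[C@@H](O)C[C@@H]1Br | target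

**Total steps:** 6. **Longest linear sequence:** 6.

## Three steps most likely to fail
1. **Step 6 (proposed new method).** Regiochemistry, diastereoselectivity and side reactions (allylic H-abstraction, dichlorocarbene from CCl3−) are all uncertain.
   Fallback (known chemistry): treat 10 with NCS in aqueous acetone to give the trans-diaxial chlorohydrin (Cl at C2, tertiary OH at C1). Then convert the tertiary OH to the bromide with net retention using SOBr2 or TMSBr, with chlorine neighbouring-group participation.
2. **Step 4 (electrochemical bromoetherification).** Competing ring-alkene bromination, 5-endo closure by the C8 oxygen, or β,γ-enone isomerization could interfere.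
   Fallback: make the 10,11-bromohydrin (NBS, aqueous THF). Then close the ring by acid-promoted SN1 6-endo etherification (CSA, CH2Cl2) through the achiral gem-dimethyl tertiary cation, and separate the C10 epimers.
3. **Step 3 (Pummerer).** Dienyl sulfide formation from the allylic α-CH2 or α-ketol rearrangement could compete.
   Fallback: perform the Pummerer reaction on the unalkylated primary sulfoxide 4 to give the α-hydroxy aldehyde. Add allylMgBr under chelation control, then cross-metathesis with 2-methyl-2-butene (Grubbs II) to install the prenyl alkene. Finally selectively oxidize the secondary alcohol (DMP) to give 7.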